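(All constants are made up.)

Choosing between the closed flask violet and the tank grey means asking how each closes its gap to balance.

| setting | violet | grey |
|---|---|---|
| substrate | 0.10 M | 0.10 M |
| time | 4.0 min |  |
| remark | everything together in a closed stirred flask, run for 4.0 min | a single well-mixed tank run continuously and read at steady state, 4.0 min in it on average |

    substrate + substrate ⇌ product (K1 = 25.0 L mol⁻¹, k1 = 0.0640 L mol⁻¹ s⁻¹)

- percent here means substrate units held: one product counts as two
- two of one species on the left: rate k times its square, two consumed each time
- the stated concentrations are those of everything mixed, before any reaction; amounts are the same in each set-up
- run time (violet): 4.0 min

- the set-up with the highest amount of product at the outlet or at the end, in percent of the substrate put in ("none" if the first two lie within 2 percentage points) (violet / grey / none)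
- amount of product at the outlet or at the end, in percent of the substrate put in, violet
- amount of product at the outlet or at the end, in percent of the substrate put in, grey

My reckoning takes two extreme versions first; both are ceilings, so each real vessel belongs below the lower of its two.

1. Suppose nothing comes back. The size of the run is then 3.07, twice the rate constant times the charge times the time. That gives violet 75.4 % and grey 56.9 %, less in grey because the tank works at its outlet concentration.
2. Suppose the vessel is left until balance. Product then holds 64.2 % of the substrate units. Violet's first limit lies above this, so balance is the tighter limit for violet. Grey's first limit lies below it, so for grey the first limit stays.
3. Replace the curve by a straight first-order closing of the gap. The closing rate (relaxation rate) is the back constant plus the forward term at balance, 0.704 min⁻¹.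
4. Violet's gap then shrinks exponentially, giving 60.3 %. Grey's gap stays at one part in one plus closing rate times mean stay, giving 47.4 %. The choice is violet.
5. At the start the true rate is 1.70 times the line's, so both figures lie low.

The forecast names violet, with violet 61.9 % (61.3 % to 62.4 %) and grey 49.2 % (48.7 % to 49.7 %), and ends: “Batch wins.” Its figures stand above my line.

The simulation gives violet, with violet 61.9 % and grey 49.2 %. In violet the forward step ran from the full charge down to 38.1 % of the substrate at the end, and the same flask reads 64.2 % after 40.0 min. In grey both steps ran steadily at one substrate concentration, 0.0508 M. With a stay 3 times as long, the closing rate puts grey at 57.4 %. That tank holds 57.8 %.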